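**Retrosynthetic overview**
- Ebenfuran V ⇐ cleavage of the C4 methyl ether next to the C3 aldehyde ⇐ 4,6-dimethoxy aldehyde ⇐ half-reduction of a coumestan lactone, which masks both the 2'-OH and the CHO.
- Coumestan ⇐ key C3–C3a bond: C3 of 4,7-dihydroxycoumarin (normally nucleophilic) is used as an oxidatively generated enolonium/α-carbonyl radical equivalent and joined to the ortho carbon of a symmetric, para-blocked 3,5-dimethoxyphenol; the furan C–O bond then closes by dehydration.
- Phenol ⇐ meta C–H borylation/oxidation of a 2-alkyl-1,3-dimethoxybenzene ⇐ 2-lithio-1,3-dimethoxybenzene + 2,2-dimethyloxetane.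
- Ring order: the A-ring benzene and the coumarin (B ring + pyranone) are bought; the furan ring forms in the key step; the pyranone is opened in the next step.

Assumption: Ebenfuran V has no stereocentre, so "single enantiomer" requires no stereocontrol; the open hydroxy-aldehyde drawn is the target.

**Step 1**
Reactants: 1 1,3-dimethoxybenzene; 2 2,2-dimethyloxetane
Product: 4 4-(2,6-dimethoxyphenyl)-2-methylbutan-2-ol, via 2,6-dimethoxyphenyllithium 3 (not isolated)
Conditions: n-BuLi (1.1 equiv), THF, 0 °C → rt; then 2 (1.2 equiv), BF3·OEt2 (1.2 equiv), −78 → −20 °C; aq. NH4Cl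
Reagents that add atoms: none
Why: Directed ortho-metalation between the two methoxy groups gives 3, and BF3-activated SN2 opening of the oxetane at its unhindered CH2 delivers the complete 3-hydroxy-3-methylbutyl chain in one operation.

**Step 2**
Reactants: 4 4-(2,6-dimethoxyphenyl)-2-methylbutan-2-ol
Product: 6 4-(3-hydroxy-3-methylbutyl)-3,5-dimethoxyphenol, via aryl pinacol boronate 5 (not isolated)
Conditions: [Ir(OMe)(cod)]2 (1.5 mol %), dtbpy (3 mol %), B2pin2 (1.5 equiv), THF, 80 °C; then aq. NaOH, 30 % H2O2, 0 °C → rt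
Reagents that add atoms: hydrogen peroxide, OO (supplies the phenolic oxygen); bis(pinacolato)diboron, CC1(C)OB(OC1(C)C)B1OC(C)(C)C(C)(C)O1 (supplies the Bpin group of intermediate 5 only)
Why: Sterically controlled Ir-catalysed C–H borylation hits the only C–H without an ortho substituent (para to the alkyl chain), and the boronate is oxidised in the same pot to the phenol (one-pot borylation/oxidation); the tertiary alcohol is at most transiently O-borylated.

**Step 3 (key step)**
Reactants: 6 4-(3-hydroxy-3-methylbutyl)-3,5-dimethoxyphenol; 7 4,7-dihydroxycoumarin (1.5 equiv)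
Product: 9 3-hydroxy-8-(3-hydroxy-3-methylbutyl)-7,9-dimethoxy-6H-[1]benzofuro[3,2-c]chromen-6-one, via 3-aryl-4,7-dihydroxycoumarin 8 (not isolated)
Conditions: FeCl3 (10 mol %), 1,10-phenanthroline (10 mol %), (t-BuO)2 (2.5 equiv), DCE/TFE 4:1, 70 °C; then AcOH, 80 °C
Reagents that add atoms: none
Why: Proposed new method: Fe(III)/peroxide oxidises the Fe-bound enol of 7 to an electrophilic C3 α-carbonyl radical/enolonium equivalent, so that this normally nucleophilic carbon is captured by the equally nucleophilic ortho carbon of phenol 6 (both ortho sites equivalent, para site blocked, hence one regioisomer) to give 8, whose phenol OH and coumarin C4–OH then dehydrate to the furan; the closest known reaction types are the Fe-catalysed oxidative coupling–annulation of acyclic β-keto esters (including 2,4-dimethoxybenzoylacetate) with phenols to 2-arylbenzofuran-3-carboxylates and the Mn(III)/Ce(IV)/Ag(I) oxidative [3+2] annulation of 4-hydroxycoumarin with electron-rich alkenes.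

**Step 4**
Reactants: 9 3-hydroxy-8-(3-hydroxy-3-methylbutyl)-7,9-dimethoxy-6H-[1]benzofuro[3,2-c]chromen-6-one
Product: 11 2-(2,4-dihydroxyphenyl)-5-(3-hydroxy-3-methylbutyl)-4,6-dimethoxy-1-benzofuran-3-carbaldehyde, via lactol 10 (not isolated)
Conditions: DIBAL-H (4 equiv), THF/CH2Cl2, −78 °C; aq. Rochelle salt
Reagents that add atoms: none
Why: DIBAL-H half-reduction of the aryl lactone stops at the aluminium lactolate of 10 at −78 °C, and on work-up the lactol opens to the 2'-phenol and the 3-carbaldehyde because that aldehyde is a stabilised vinylogous formate; two of the four equivalents only deprotonate the OH groups.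

**Step 5**
Reactants: 11 2-(2,4-dihydroxyphenyl)-5-(3-hydroxy-3-methylbutyl)-4,6-dimethoxy-1-benzofuran-3-carbaldehyde
Product: 12 Ebenfuran V [2-(2,4-dihydroxyphenyl)-4-hydroxy-5-(3-hydroxy-3-methylbutyl)-6-methoxy-1-benzofuran-3-carbaldehyde]
Conditions: MgI2·OEt2 (4 equiv), toluene/Et2O, 70 °C; aq. NH4Cl/Na2S2O3
Reagents that add atoms: none
Why: Chelation-assisted ether cleavage: Mg(II) bridges the formyl oxygen and the neighbouring C4 methoxy oxygen (also the only methoxy twisted out of plane by two ortho neighbours), iodide removes that methyl by SN2, and the C6 methoxy and the tertiary alcohol are not touched by this weak Lewis acid.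

**Compound list**
1 | 1,3-dimethoxybenzene | COc1cccc(OC)c1 | starting material
2 | 2,2-dimethyloxetane | CC1(C)CCO1 | starting material
3 | 2,6-dimethoxyphenyllithium | [Li]c1c(OC)cccc1OC | intermediate
4 | 4-(2,6-dimethoxyphenyl)-2-methylbutan-2-ol | COc1cccc(OC)c1CCC(C)(C)O | intermediate
5 | 4-[2,6-dimethoxy-4-(4,4,5,5-tetramethyl-1,3,2-dioxaborolan-2-yl)phenyl]-2-methylbutan-2-ol | COc1cc(B2OC(C)(C)C(C)(C)O2)cc(OC)c1CCC(C)(C)O | intermediate
6 | 4-(3-hydroxy-3-methylbutyl)-3,5-dimethoxyphenol | COc1cc(O)cc(OC)c1CCC(C)(C)O | intermediate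
7 | 4,7-dihydroxycoumarin (4,7-dihydroxy-2H-chromen-2-one) | O=c1cc(O)c2ccc(O)cc2o1 | starting material
8 | 4,7-dihydroxy-3-[2-hydroxy-5-(3-hydroxy-3-methylbutyl)-4,6-dimethoxyphenyl]-2H-chromen-2-one | O=c1oc2cc(O)ccc2c(O)c1-c1c(O)cc(OC)c(CCC(C)(C)O)c1OC | intermediate
9 | 3-hydroxy-8-(3-hydroxy-3-methylbutyl)-7,9-dimethoxy-6H-[1]benzofuro[3,2-c]chromen-6-one | COc1cc2oc3c(c(=O)oc4cc(O)ccc34)c2c(OC)c1CCC(C)(C)O | intermediate
10 | 8-(3-hydroxy-3-methylbutyl)-7,9-dimethoxy-6H-[1]benzofuro[3,2-c]chromene-3,6-diol (lactol, racemic at C6, formed as its aluminium alkoxide) | COc1cc2oc3c(c2c(OC)c1CCC(C)(C)O)C(O)Oc1cc(O)ccc1-3 | intermediate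
11 | 2-(2,4-dihydroxyphenyl)-5-(3-hydroxy-3-methylbutyl)-4,6-dimethoxy-1-benzofuran-3-carbaldehyde | COc1cc2oc(-c3ccc(O)cc3O)c(C=O)c2c(OC)c1CCC(C)(C)O | intermediate
12 | Ebenfuran V, 2-(2,4-dihydroxyphenyl)-4-hydroxy-5-(3-hydroxy-3-methylbutyl)-6-methoxy-1-benzofuran-3-carbaldehyde | COc1cc2oc(-c3ccc(O)cc3O)c(C=O)c2c(O)c1CCC(C)(C)O | target

**Totals**
Total step count: 5. Longest linear sequence: 5 steps (1 → 4 → 6 → 9 → 11 → 12).

**Three steps most likely to fail, with fallbacks**

Step 3. The cyclic coumarin enol cannot chelate iron as an acyclic β-keto ester does. Phenol 6 may also homo-couple or be oxidised at its benzylic CH2, and FeCl3 may dehydrate the tertiary alcohol. The fallback sets out from 6 and comes back at 9. Commercial 2',4'-dihydroxyacetophenone is benzylated (BnBr, K2CO3, DMF) to 1-[2,4-bis(benzyloxy)phenyl]ethan-1-one F1. This is C-acylated (NaH, diethyl carbonate, THF, reflux) to ethyl 3-[2,4-bis(benzyloxy)phenyl]-3-oxopropanoate F2. F2 and 6 are joined under the same Fe(III)/peroxide conditions, now in the established acyclic chelating format, to ethyl 2-[2,4-bis(benzyloxy)phenyl]-5-(3-hydroxy-3-methylbutyl)-4,6-dimethoxy-1-benzofuran-3-carboxylate F3. Hydrogenolysis (H2, Pd/C, EtOAc) gives ethyl 2-(2,4-dihydroxyphenyl)-5-(3-hydroxy-3-methylbutyl)-4,6-dimethoxy-1-benzofuran-3-carboxylate F4, whose 2'-OH lactonises onto the ester (PPTS, toluene, 80 °C) to give 9.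

Step 4. The lactolate may collapse early and the aldehyde may be over-reduced. The fallback sets out from 9 and comes back at 11. The lactone is reduced fully (LiAlH4, THF, 0 °C, neutral work-up) to 4-[3-(hydroxymethyl)-5-(3-hydroxy-3-methylbutyl)-4,6-dimethoxy-1-benzofuran-2-yl]benzene-1,3-diol F5. The benzofuranyl carbinol alone is then re-oxidised with activated MnO2 (acetone, rt) to 11; acid is avoided throughout so that F5 does not close to the cyclic ether.

Step 5. The seven-membered Mg chelate may be too weak for clean, selective cleavage, and forcing conditions would endanger the tertiary alcohol (chroman formation once the C4–OH is free). The fallback sets out from 11 and comes back at 12. All three hydroxyls are silylated (TESOTf, 2,6-lutidine, CH2Cl2, 0 °C) to 2-[2,4-bis(triethylsilyloxy)phenyl]-4,6-dimethoxy-5-[3-methyl-3-(triethylsilyloxy)butyl]-1-benzofuran-3-carbaldehyde F6. With the tertiary alcohol shielded, the stronger chelating Lewis acid BCl3 (CH2Cl2, −78 → −40 °C) cleaves the C4 methyl ether to 2-[2,4-bis(triethylsilyloxy)phenyl]-4-hydroxy-6-methoxy-5-[3-methyl-3-(triethylsilyloxy)butyl]-1-benzofuran-3-carbaldehyde F7. Buffered fluoride (TBAF/AcOH, THF, 0 °C) then removes the silyl groups to give 12.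

**Further compounds**
F1 | step 3 | 1-[2,4-bis(benzyloxy)phenyl]ethan-1-one | CC(=O)c1ccc(OCc2ccccc2)cc1OCc1ccccc1
F2 | step 3 | ethyl 3-[2,4-bis(benzyloxy)phenyl]-3-oxopropanoate | CCOC(=O)CC(=O)c1ccc(OCc2ccccc2)cc1OCc1ccccc1
F3 | step 3 | ethyl 2-[2,4-bis(benzyloxy)phenyl]-5-(3-hydroxy-3-methylbutyl)-4,6-dimethoxy-1-benzofuran-3-carboxylate | CCOC(=O)c1c(-c2ccc(OCc3ccccc3)cc2OCc2ccccc2)oc2cc(OC)c(CCC(C)(C)O)c(OC)c12
F4 | step 3 | ethyl 2-(2,4-dihydroxyphenyl)-5-(3-hydroxy-3-methylbutyl)-4,6-dimethoxy-1-benzofuran-3-carboxylate | CCOC(=O)c1c(-c2ccc(O)cc2O)oc2cc(OC)c(CCC(C)(C)O)c(OC)c12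
F5 | step 4 | 4-[3-(hydroxymethyl)-5-(3-hydroxy-3-methylbutyl)-4,6-dimethoxy-1-benzofuran-2-yl]benzene-1,3-diol | COc1cc2oc(-c3ccc(O)cc3O)c(CO)c2c(OC)c1CCC(C)(C)O
F6 | step 5 | 2-[2,4-bis(triethylsilyloxy)phenyl]-4,6-dimethoxy-5-[3-methyl-3-(triethylsilyloxy)butyl]-1-benzofuran-3-carbaldehyde | COc1cc2oc(-c3ccc(O[Si](CC)(CC)CC)cc3O[Si](CC)(CC)CC)c(C=O)c2c(OC)c1CCC(C)(C)O[Si](CC)(CC)CC
F7 | step 5 | 2-[2,4-bis(triethylsilyloxy)phenyl]-4-hydroxy-6-methoxy-5-[3-methyl-3-(triethylsilyloxy)butyl]-1-benzofuran-3-carbaldehyde | COc1cc2oc(-c3ccc(O[Si](CC)(CC)CC)cc3O[Si](CC)(CC)CC)c(C=O)c2c(O)c1CCC(C)(C)O[Si](CC)(CC)CC
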